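The oxolane ring carries the aryl group on C2, the CH2O arm on C3 and the hydroxyl on C4 all cis, so H-2, H-3 and H-4 share one face. The aryl–C2 bond is therefore forged while C2 is still the carbonyl carbon of a γ-lactone bonded to O1: 3,4-dimethoxyphenyllithium adds to a lactone whose C3-CH2O and C4-O are bridged by a silylene, and the adduct is dehydrated in the same flask to a flat 2-aryl-4,5-dihydrofuran. The purchased C4 stereocenter, through that temporary six-membered ring, then directs a single syn-hydrogenation that sets C2 and C3 together. Desilylation and selective primary acylation complete the target.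

Key step: step 3

Remark: ring atoms keep the numbering O1, C2, C3, C4, C5 of the target oxolane in every intermediate; the target is read as (2R,3S,4R), which places aryl, CH2O and OH all cis.

Step 1
Reactants: 1 (R)-3-hydroxy-γ-butyrolactone
Product: 3 (3R,4R)-4-hydroxy-3-(hydroxymethyl)oxolan-2-one, via dilithium enolate-alkoxide 2 (not isolated)
Conditions: LiN(iPr)2 (2.2 equiv), THF, −78 → −40 °C; CH2O (gas), −78 °C; AcOH
Reagents that add atoms: formaldehyde, C=O
Why: Fráter–Seebach-type aldol addition, in which the dilithium enolate-alkoxide 2 should add formaldehyde at C3 anti to the C4 alkoxide to give the trans diol, although the C3 configuration is irrelevant because step 3 makes C3 planar.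

Step 2
Reactants: 3 (3R,4R)-4-hydroxy-3-(hydroxymethyl)oxolan-2-one
Product: 4 (3R,4R) trans-fused lactone bridged from C3-CH2O to C4-O by di-tert-butylsilylene
Conditions: tBu2Si(OTf)2, 2,6-lutidine, DMF, 0 °C → rt
Reagents that add atoms: di-tert-butylsilyl bis(trifluoromethanesulfonate), CC(C)(C)[Si](OS(=O)(=O)C(F)(F)F)(OS(=O)(=O)C(F)(F)F)C(C)(C)C
Why: Standard silylene protection of a 1,3-diol with the ditriflate and a hindered pyridine base, giving a trans-fused six-membered dioxasilinane of the kind known for 3,5-O-silylene arabinofuranosides, with no stereocenter formed or touched.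

Step 3
Reactants: 4 (3R,4R) trans-fused silylene lactone; 5 4-bromo-1,2-dimethoxybenzene
Product: 9 (4R)-2-(3,4-dimethoxyphenyl)-4,5-dihydrofuran bridged from C3-CH2O to C4-O by di-tert-butylsilylene, via 3,4-dimethoxyphenyllithium 6 (not isolated), via lithium hemiketalate 7 (not isolated), via hemiketal trifluoroacetate 8 (not isolated)
Conditions: 5, n-BuLi, THF, −78 °C; then 4, −78 °C; (CF3CO)2O, −78 °C; Et3N, −78 → 0 °C
Reagents that add atoms: none
Why: Bromine–lithium exchange gives 6, which adds once to the lactone carbonyl C2 of 4 to form the C2–aryl bond as the cyclic lithium hemiketalate 7; O-trifluoroacetylation to 8, ionization assisted by O1 and the electron-rich aryl group, and loss of H-3 to Et3N (E1 elimination) should then deliver the enol ether 9. The closest known reaction types are the aryllithium addition to sugar lactones used for C-aryl glycosides and the acylative dehydration of the resulting hemiketals to 1-aryl glycals. No ring is closed. The only new stereocenter, the hemiketal carbon C2 of 7 and 8, is left uncontrolled on purpose and is erased together with C3 when the C2=C3 bond forms, while C4 is untouched. The step needs mono-addition and carbonyl addition in preference to deprotonation at C3, which the low temperature, the persistence of the tetrahedral adduct 7 and the hindered tertiary C3–H should secure, and a single elimination regiochemistry, which is guaranteed because H-3 is the only β-hydrogen. Acylating 7 before any aqueous work-up avoids the ring-open γ-hydroxy aryl ketone tautomer, which would not dehydrate cleanly.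

Step 4
Reactants: 9 silylene-bridged (4R)-2-aryl-4,5-dihydrofuran
Product: 10 all-cis (2R,3R,4R)-2-(3,4-dimethoxyphenyl)oxolane bridged from C3-CH2O to C4-O by di-tert-butylsilylene
Conditions: H2 (10 bar), 10% Pd/C, Et3N, EtOAc, rt
Reagents that add atoms: none
Why: Heterogeneous catalytic syn-hydrogenation of a 1-aryl-glycal-type enol ether, in which the chair dioxasilinane ring with its tert-butyl groups lies wholly on the face of the C4–O bond, so both hydrogens should add to C2 and C3 from the opposite face, giving the cis ring fusion and placing aryl, CH2O and the C4 oxygen all cis (C2 and C3 set in one event under control of C4), while Et3N tempers hydrogenolysis of the benzylic C2–O1 bond.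

Step 5
Reactants: 10 all-cis silylene-bridged 2-aryloxolane
Product: 11 (2R,3S,4R)-2-(3,4-dimethoxyphenyl)-3-(hydroxymethyl)oxolan-4-ol
Conditions: HF·pyridine, pyridine, THF, 0 °C → rt
Reagents that add atoms: none
Why: Fluoride-mediated desilylation driven by Si–F bond formation, buffered with pyridine so that the benzylic C2–O1 bond should not ionize and no stereocenter is touched.

Step 6
Reactants: 11 (2R,3S,4R)-2-(3,4-dimethoxyphenyl)-3-(hydroxymethyl)oxolan-4-ol; 12 3,4-dimethoxybenzoyl chloride
Product: 13 [(2R,3S,4R)-2-(3,4-dimethoxyphenyl)-4-hydroxyoxolan-3-yl]methyl 3,4-dimethoxybenzoate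
Conditions: 2,4,6-collidine, CH2Cl2, −40 → 0 °C
Reagents that add atoms: none
Why: Kinetically selective esterification of the primary hydroxyl over the hindered secondary C4 hydroxyl on the crowded all-cis face, using a slight excess of the aroyl chloride with a hindered base at low temperature and no acyl-transfer catalyst.

Compound list
1 | (R)-3-hydroxy-γ-butyrolactone, (4R)-4-hydroxyoxolan-2-one | O=C1C[C@@H](O)CO1 | starting material
2 | dilithium enolate-alkoxide of 1 (C2 lithium enolate, C4 lithium alkoxide, 4R) | [Li]OC1=C[C@@H](O[Li])CO1 | intermediate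
3 | (3R,4R)-4-hydroxy-3-(hydroxymethyl)oxolan-2-one (CH2OH and OH trans) | O=C1[C@H](CO)[C@@H](O)CO1 | intermediate
4 | (3R,4R) trans-fused lactone: di-tert-butylsilylene ether bridging the C3-CH2O and C4-O of 3 (six-membered dioxasilinane fused at C3–C4) | O=C1[C@@H]2CO[Si](C(C)(C)C)(C(C)(C)C)O[C@H]2CO1 | intermediate
5 | 4-bromo-1,2-dimethoxybenzene (4-bromoveratrole) | COc1ccc(Br)cc1OC | starting material
6 | 3,4-dimethoxyphenyllithium | [Li]c1ccc(OC)c(OC)c1 | intermediate
7 | lithium hemiketalate: 2-(3,4-dimethoxyphenyl)-2-(lithiooxy) adduct of 4 (C2 epimers, C3 R, C4 R) | [Li]OC1(c2ccc(OC)c(OC)c2)[C@@H]3CO[Si](C(C)(C)C)(C(C)(C)C)O[C@H]3CO1 | intermediate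
8 | hemiketal trifluoroacetate: 2-(3,4-dimethoxyphenyl)-2-(trifluoroacetoxy) derivative of 4 (C2 epimers, C3 R, C4 R) | O=C(OC1(c2ccc(OC)c(OC)c2)[C@@H]3CO[Si](C(C)(C)C)(C(C)(C)C)O[C@H]3CO1)C(F)(F)F | intermediate
9 | (4R)-2-(3,4-dimethoxyphenyl)-4,5-dihydrofuran with C2=C3 double bond, its C3-CH2O and C4-O bridged by di-tert-butylsilylene | COc1ccc(C2=C3CO[Si](C(C)(C)C)(C(C)(C)C)O[C@H]3CO2)cc1OC | intermediate
10 | all-cis (2R,3R,4R)-2-(3,4-dimethoxyphenyl)oxolane with C3-CH2O and C4-O bridged by di-tert-butylsilylene, cis-fused (the C3 descriptor differs from the target only through the CIP rank of the O–Si branch) | CC(C)(C)[Si]1(C(C)(C)C)OC[C@H]2[C@H](CO[C@H]2c2ccc(OC)c(OC)c2)O1 | intermediate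
11 | (2R,3S,4R)-2-(3,4-dimethoxyphenyl)-3-(hydroxymethyl)oxolan-4-ol (all-cis diol) | OC[C@H]1[C@@H](O)CO[C@H]1c1ccc(OC)c(OC)c1 | intermediate
12 | 3,4-dimethoxybenzoyl chloride (veratroyl chloride) | COc1ccc(C(Cl)=O)cc1OC | starting material
13 | [(2R,3S,4R)-2-(3,4-dimethoxyphenyl)-4-hydroxyoxolan-3-yl]methyl 3,4-dimethoxybenzoate | COc1ccc(C(=O)OC[C@H]2[C@@H](O)CO[C@H]2c2ccc(OC)c(OC)c2)cc1OC | target

Total step count: 6
Longest linear sequence: 6 steps (1 → 3 → 4 → 9 → 10 → 11 → 13)

Steps most likely to fail

Step 3. The aryllithium may deprotonate C3 of the lactone instead of adding. The tetrahedral adduct may also collapse to the ring-open aryl ketone before it is acylated, which would lead to double addition or to acylation of the primary alkoxide. The fallback sets out from 4 and makes the same C2–aryl bond by cross-coupling, with no hemiketal on the way. Deprotonation of 4 with KN(SiMe3)2 in the presence of (PhO)2P(O)Cl (THF/HMPA, −78 °C) should give the ketene acetal diphenyl phosphate F1. Suzuki–Miyaura coupling of F1 with 3,4-dimethoxyphenylboronic acid (Pd(PPh3)4, aqueous Na2CO3, DME, 60 °C) should then give 9, where the route resumes.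

Step 4. Saturation of the tetrasubstituted enol ether may be slow, and forcing it may cause hydrogenolysis of the benzylic C2–O1 bond or loss of the C4 oxygen with aromatization to a furan on the catalyst. The fallback sets out from 9 and replaces surface hydrogenation by ionic hydrogenation (Et3SiH, CF3CO2H, CH2Cl2, −78 °C). A proton should be delivered to C3 and then hydride to C2, both from the open convex face of the cis-fused bicycle, which should give 10 directly, where the route resumes. No new isolable compound is made (entry F0).

Step 1. Gaseous formaldehyde may add more than once or revert by retro-aldol, and the very polar diol may be lost or dehydrated during isolation. The fallback sets out from 1 and replaces the aldol by an alkylation. The same dianion 2 is treated with benzyl chloromethyl ether (Fráter–Seebach alkylation, anti to the C4 alkoxide) to give the organic-soluble (3R,4R)-3-[(benzyloxy)methyl]-4-hydroxyoxolan-2-one F2. Hydrogenolysis (H2, 10% Pd/C, EtOH, rt) should then give 3, where the route resumes.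

Further compounds
F1 | step 3 | ketene acetal diphenyl phosphate of 4: (4R)-2-(diphenoxyphosphoryloxy)-4,5-dihydrofuran with C3-CH2O and C4-O bridged by di-tert-butylsilylene | O=P(Oc1ccccc1)(Oc1ccccc1)OC1=C2CO[Si](C(C)(C)C)(C(C)(C)C)O[C@H]2CO1
F0 | step 4 | none | none
F2 | step 1 | (3R,4R)-3-[(benzyloxy)methyl]-4-hydroxyoxolan-2-one | O=C1[C@H](COCc2ccccc2)[C@@H](O)CO1
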